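The pyran ring (O1, C2, C3, C4, C4a, C8a) is traced back to the furanone ring of a 2-phenylbenzofuran-3(2H)-one by excising C3, its only CH2 group. In the key step a Dowd–Beckwith rearrangement walks an exocyclic CH2 radical at C2 into the C2–C4 bond. This gives the six-membered ketone in one operation. It exploits that C2 carries both O1 and the phenyl ring, which stabilise the expanded radical, and that C4 is carbonyl-derived. The precursor is a racemic 2-(iodomethyl)-2-phenylcoumaranone bearing both methoxy groups and the prenyl chain. The racemic, base-labile flavanone is then funnelled into one cis-alcohol by dynamic kinetic transfer hydrogenation, and C4 is inverted.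

Key step: step 5

Remark on the chemistry: the SMILES encodes (2S,4R), the 2,4-trans isomer, with phenyl and hydroxyl on opposite faces. Flavan numbering (O1, C2, C3, C4, C4a, C5–C8, C8a) is used for the atoms of all intermediates, so benzofuranone C3 is called C4.

Step 1
Reactants: 1 3,5-dimethoxyphenol; 2 3-methylbut-2-en-1-ol (prenol)
Product: 3 3,5-dimethoxy-2-(3-methylbut-2-en-1-yl)phenol
Conditions: acidic Al2O3, ClCH2CH2Cl, reflux (1 in excess)
Reagents that add atoms: none
Why: Alumina-templated ortho-selective Friedel–Crafts allylation, in which the surface binds the phenol OH and the allylic alcohol side by side, so the prenyl cation equivalent reaches one of the two equivalent ortho carbons rather than the carbon between the methoxy groups; no stereocentre is formed.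

Step 2
Reactants: 3 3,5-dimethoxy-2-(3-methylbut-2-en-1-yl)phenol; 4 rac-2-bromo-2-phenylacetic acid
Product: 5 rac-2-[3,5-dimethoxy-2-(3-methylbut-2-en-1-yl)phenoxy]-2-phenylacetic acid
Conditions: NaH (2.2 equiv), DMF, 0 °C to rt; 1 M HCl work-up
Reagents that add atoms: none
Why: Williamson ether synthesis, in which the sodium phenoxide displaces the activated benzylic α-bromide of the carboxylate salt by SN2; the new stereocentre is racemic, which is harmless because it is erased in steps 4 and 5.

Step 3
Reactants: 5 rac-2-[3,5-dimethoxy-2-(3-methylbut-2-en-1-yl)phenoxy]-2-phenylacetic acid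
Product: 7 rac-4,6-dimethoxy-7-(3-methylbut-2-en-1-yl)-2-phenylbenzofuran-3(2H)-one, via mixed trifluoroacetic anhydride 6 (not isolated)
Conditions: (CF3CO)2O (1.5 equiv), CH2Cl2, 0 °C, Ar; aq. NaHCO3 work-up
Reagents that add atoms: none
Why: Intramolecular Friedel–Crafts acylation through the mixed anhydride, in which only the free carbon ortho to the ether oxygen can reach the acyl group (five-membered closure) and its ortho and para methoxy groups activate it enough that no Lewis acid is needed and the prenyl alkene should survive; C2 stays racemic and enolisable.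

Step 4
Reactants: 7 rac-4,6-dimethoxy-7-(3-methylbut-2-en-1-yl)-2-phenylbenzofuran-3(2H)-one
Product: 8 rac-2-(iodomethyl)-4,6-dimethoxy-7-(3-methylbut-2-en-1-yl)-2-phenylbenzofuran-3(2H)-one
Conditions: NaH (1.1 equiv), THF, 0 °C, Ar; CH2I2 (5 equiv), rt to 45 °C, dark
Reagents that add atoms: diiodomethane ICI
Why: C-Alkylation of the soft, tightly ion-paired sodium enolate at C2 by the soft electrophile CH2I2, the usual entry to α-(halomethyl) ketones for radical ring expansion; excess CH2I2 suppresses a second displacement, and the quaternary centre is racemic.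

Step 5
Reactants: 8 rac-2-(iodomethyl)-4,6-dimethoxy-7-(3-methylbut-2-en-1-yl)-2-phenylbenzofuran-3(2H)-one
Product: 9 rac-5,7-dimethoxy-8-(3-methylbut-2-en-1-yl)-2-phenylchroman-4-one
Conditions: Bu3SnH (1.2 equiv, syringe pump), AIBN (0.1 equiv), PhH (0.01 M), reflux
Reagents that add atoms: none
Why: Dowd–Beckwith ring expansion (radical 1,2-acyl shift): the stannyl radical abstracts iodine from 8, and the primary radical adds to the adjacent C4 carbonyl carbon in a 3-exo-trig closure to give a cyclopropyloxy radical fused to the furanone. β-Scission of the shared C2–C4 bond restores the ketone and turns the five-membered ring (O1, C2, C4, C4a, C8a) into the six-membered one with the former exocyclic CH2 as C3, so the six-membered ring arises by fragmentation and not by a direct closure. The substrate directs this scission, because it leaves a benzylic, α-oxygenated radical at C2, whereas the alternatives return the primary radical or would give an aryl radical. The closest known reactions are the one-carbon expansions of 2-(halomethyl)cycloalkanones and 2-(halomethyl)indanones. The new stereocentre C2 forms by unselective hydrogen transfer from Bu3SnH to a planar radical, so 9 is racemic by design and C2 is fixed only in step 6. The acyl shift must outrun direct reduction, the slower 1,2-phenyl shift and attack on the prenyl alkene, which slow stannane addition at high dilution and the proximity of the carbonyl group secure.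

Step 6
Reactants: 9 rac-5,7-dimethoxy-8-(3-methylbut-2-en-1-yl)-2-phenylchroman-4-one
Product: 11 (2S,4S)-5,7-dimethoxy-8-(3-methylbut-2-en-1-yl)-2-phenylchroman-4-ol (2,4-cis), via ring-opened chalcone 10 (not isolated)
Conditions: RuCl[(S,S)-TsDPEN](p-cymene) (2 mol %), HCO2H, DBU (slight excess over HCO2H), MeCN, 40 °C
Reagents that add atoms: none
Why: Noyori asymmetric transfer hydrogenation run as a dynamic kinetic resolution, a known process for 2-substituted chroman-4-ones: DBU interconverts the enantiomers of 9 by retro-oxa-Michael/oxa-Michael reaction through 10, and the (S,S)-catalyst delivers hydride to the Re face of C4=O (4S) rapidly only in the (2S)-ketone, where this is the pseudo-axial attack leading to the 2,4-cis alcohol, so the catalyst sets both stereocentres.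

Step 7
Reactants: 11 (2S,4S)-5,7-dimethoxy-8-(3-methylbut-2-en-1-yl)-2-phenylchroman-4-ol
Product: 13 (2S,4R)-5,7-dimethoxy-8-(3-methylbut-2-en-1-yl)-2-phenylchroman-4-ol (2,4-trans), via inverted acetate 12 (not isolated)
Conditions: PPh3, DIAD, AcOH (1.2 equiv each), THF, −20 to 0 °C; solvent switch; K2CO3 (cat.), MeOH, 0 °C
Reagents that add atoms: acetic acid CC(=O)O
Why: Mitsunobu reaction, in which acetate displaces the oxyphosphonium group at C4 with inversion along the pseudo-axial trajectory anti to the equatorial 2-phenyl group (an ion-pair pathway should attack the same face); acetate is chosen as a poor leaving group so that 12 does not ionise, and base-catalysed transesterification cleaves only the acyl–oxygen bond, leaving C4 and C2 untouched.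

Compound list
1 | 3,5-dimethoxyphenol | COc1cc(O)cc(OC)c1 | starting material
2 | 3-methylbut-2-en-1-ol (prenol) | CC(C)=CCO | starting material
3 | 3,5-dimethoxy-2-(3-methylbut-2-en-1-yl)phenol | COc1cc(O)c(CC=C(C)C)c(OC)c1 | intermediate
4 | rac-2-bromo-2-phenylacetic acid | OC(=O)C(Br)c1ccccc1 | starting material
5 | rac-2-[3,5-dimethoxy-2-(3-methylbut-2-en-1-yl)phenoxy]-2-phenylacetic acid | COc1cc(OC)c(CC=C(C)C)c(c1)OC(c1ccccc1)C(=O)O | intermediate
6 | mixed anhydride of 5 with trifluoroacetic acid (racemic, not isolated) | COc1cc(OC)c(CC=C(C)C)c(c1)OC(c1ccccc1)C(=O)OC(=O)C(F)(F)F | intermediate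
7 | rac-4,6-dimethoxy-7-(3-methylbut-2-en-1-yl)-2-phenylbenzofuran-3(2H)-one | COc1cc(OC)c2c(c1CC=C(C)C)OC(c1ccccc1)C2=O | intermediate
8 | rac-2-(iodomethyl)-4,6-dimethoxy-7-(3-methylbut-2-en-1-yl)-2-phenylbenzofuran-3(2H)-one | COc1cc(OC)c2c(c1CC=C(C)C)OC(CI)(c1ccccc1)C2=O | intermediate
9 | rac-5,7-dimethoxy-8-(3-methylbut-2-en-1-yl)-2-phenylchroman-4-one | COc1cc(OC)c2c(c1CC=C(C)C)OC(c1ccccc1)CC2=O | intermediate
10 | (E)-1-[2-hydroxy-4,6-dimethoxy-3-(3-methylbut-2-en-1-yl)phenyl]-3-phenylprop-2-en-1-one (not isolated) | COc1cc(OC)c(C(=O)/C=C/c2ccccc2)c(O)c1CC=C(C)C | intermediate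
11 | (2S,4S)-5,7-dimethoxy-8-(3-methylbut-2-en-1-yl)-2-phenylchroman-4-ol (2,4-cis) | COc1cc(OC)c2c(c1CC=C(C)C)O[C@H](c1ccccc1)C[C@@H]2O | intermediate
12 | (2S,4R)-5,7-dimethoxy-8-(3-methylbut-2-en-1-yl)-2-phenylchroman-4-yl acetate (2,4-trans, not isolated) | COc1cc(OC)c2c(c1CC=C(C)C)O[C@H](c1ccccc1)C[C@H]2OC(C)=O | intermediate
13 | (2S,4R)-5,7-dimethoxy-8-(3-methylbut-2-en-1-yl)-2-phenylchroman-4-ol (2,4-trans) | COc1cc(OC)c2c(c1CC=C(C)C)O[C@H](c1ccccc1)C[C@H]2O | target

Total steps: 7. Longest linear sequence: 7 (from 1).

Steps most likely to fail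

1. Step 5. Three processes would erode the ring expansion: hydrogen transfer to the primary radical before the acyl shift, a competing 1,2-phenyl shift, and cyclisation of the expanded C2 radical onto the prenyl double bond. The fallback is polar instead of radical; it sets out from 8 and comes back at 9. Iodine–lithium exchange with t-BuLi (Et2O–pentane, −100 °C) triggers an intramolecular Barbier-type 3-exo addition to the ketone. After a cold quench this should give the fused cyclopropanol rac-4,6-dimethoxy-3-(3-methylbut-2-en-1-yl)-1a-phenyl-1a,6b-dihydro-1H-cyclopropa[b]benzofuran-6b-ol F1. K2CO3 in MeOH then opens its alkoxide as a homoenolate at the internal bond, towards the benzylic carbon C2, and protonation gives 9.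

2. Step 6. Racemisation by retro-oxa-Michael reaction may be slower than reduction of the mismatched enantiomer, which would cost enantio- and diastereopurity or stall the reaction at half conversion. Reduction of the ring-opened enone may also drain material. The fallback separates reduction from resolution; it sets out from 9 and comes back at 11. NaBH4 (MeOH, 0 °C) attacks pseudo-axially and should give the racemic 2,4-cis alcohol rac-(2S*,4S*)-5,7-dimethoxy-8-(3-methylbut-2-en-1-yl)-2-phenylchroman-4-ol F2. Immobilised lipase B from Candida antarctica with vinyl acetate in MTBE then acylates the (4R)-configured enantiomer, following the empirical preference for aryl alkyl carbinols, to (2R,4R)-5,7-dimethoxy-8-(3-methylbut-2-en-1-yl)-2-phenylchroman-4-yl acetate F3. This leaves 11 to be separated by chromatography.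

3. Step 7. The activated C4–O bond sits on a benzylic carbon flanked by three ring oxygens. Premature ionisation could therefore lead to loss of a C3 proton or to incomplete inversion. The fallback avoids any leaving group at C4; it sets out from 11 and comes back at 13. Dess–Martin periodinane (NaHCO3, CH2Cl2) oxidises 11 to (2S)-5,7-dimethoxy-8-(3-methylbut-2-en-1-yl)-2-phenylchroman-4-one F4 without touching C2. L-Selectride (THF, −78 °C) then attacks from the pseudo-equatorial side, as bulky hydrides do on conformationally anchored six-membered ketones, to place the 4-OH pseudo-axial and trans to the 2-phenyl group.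

Further compounds
F1 | step 5 | rac-4,6-dimethoxy-3-(3-methylbut-2-en-1-yl)-1a-phenyl-1a,6b-dihydro-1H-cyclopropa[b]benzofuran-6b-ol | COc1cc(OC)c2c(c1CC=C(C)C)OC1(c3ccccc3)CC21O
F2 | step 6 | rac-(2S*,4S*)-5,7-dimethoxy-8-(3-methylbut-2-en-1-yl)-2-phenylchroman-4-ol (both enantiomers) | COc1cc(OC)c2c(c1CC=C(C)C)O[C@H](c1ccccc1)C[C@@H]2O.COc1cc(OC)c2c(c1CC=C(C)C)O[C@@H](c1ccccc1)C[C@H]2O
F3 | step 6 | (2R,4R)-5,7-dimethoxy-8-(3-methylbut-2-en-1-yl)-2-phenylchroman-4-yl acetate | COc1cc(OC)c2c(c1CC=C(C)C)O[C@@H](c1ccccc1)C[C@H]2OC(C)=O
F4 | step 7 | (2S)-5,7-dimethoxy-8-(3-methylbut-2-en-1-yl)-2-phenylchroman-4-one | COc1cc(OC)c2c(c1CC=C(C)C)O[C@H](c1ccccc1)CC2=O
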